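A direct plan would ionise the benzyl alcohol A1 (2,3-dibromo-4-(hydroxymethyl)-6-methoxyphenol) with acid, would trap the cation with 2-bromo-1,3,5-trimethoxybenzene A2 in a Friedel–Crafts benzylation, and would then cleave the four methyl ethers of the diarylmethane A3 with BBr3.
The benzylation would be weakest: acid strong enough to ionise the electron-poor A1 could also cause its self-condensation, a second benzylation of A3 and proton-induced bromine transfer from A2.
The fourfold ether cleavage would come next: excess BBr3 and the HBr it forms would act on an acid-labile benzylphloroglucinol that can lose its ring B bromine or its benzyl group after ipso protonation.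
The reduction of an aldehyde to A1 and the methyl masking of ring B would add operations without adding skeleton.

The new route would disconnect ring B itself. Its 1,3,5-trioxygenated ring with alternating carbon substituents (C1 CH2Ar, C3 H, C5 Br) is the pattern of a cyclised polyketide, so the six carbons are traced to an open-chain 2-(arylmethyl)-3,5-dioxopimelate, made from a malonate unit and an acetoacetate unit. The key step, a Claisen (Dieckmann-type) cyclisation with aromatisation, would close ring B with its three free hydroxyls, the CH2Ar group already in place and an ester blocking one ring carbon, so that bromine could enter only at the last one. No aryl–CH2 bond would be made by Friedel–Crafts chemistry, ring B would never carry ethers, and no BBr3 step would be needed.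

Key step: step 7

Remark: compounds 8, 10 and 11 carry one stereocentre (the carbon bearing the arylmethyl group) and would be racemic; this carbon becomes an aromatic carbon of ring B in step 7, so no stereocontrol is needed. Compound 9 is the commercial reagent known as Chan's diene.

Step 1
Reactants: 1 5-bromovanillin (3-bromo-4-hydroxy-5-methoxybenzaldehyde)
Product: 2 5,6-dibromovanillin (2,3-dibromo-4-hydroxy-5-methoxybenzaldehyde)
Conditions: Br2 (1.2 equiv), Fe powder (5 mol %), AcOH, 25 to 40 °C
Reagents that add atoms: bromine BrBr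
Why: Electrophilic aromatic bromination should go para to the methoxy group, the only activated position left once both positions ortho and the position para to the hydroxyl are occupied, which gives the 2,3-dibromo-4,5-dioxygenated pattern of ring A.

Step 2
Reactants: 2 5,6-dibromovanillin
Product: 3 2,3-dibromo-4,5-dihydroxybenzaldehyde
Conditions: AlCl3 (1.3 equiv), pyridine (4.5 equiv), CH2Cl2, reflux; then 2 M HCl
Reagents that add atoms: none
Why: AlCl3–pyridine demethylation should cleave the methyl ether selectively because the neighbouring phenol chelates aluminium and activates the O–CH3 bond for SN2 attack by pyridine, while the aldehyde and the aryl bromides are inert.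

Step 3
Reactants: 3 2,3-dibromo-4,5-dihydroxybenzaldehyde
Product: 4 6,7-dibromo-2,2-dimethyl-1,3-benzodioxole-5-carbaldehyde
Conditions: 2,2-dimethoxypropane (4 equiv), TsOH·H2O (5 mol %), toluene, reflux with removal of MeOH (4 Å sieves in a Soxhlet); brief aqueous work-up
Reagents that add atoms: 2,2-dimethoxypropane COC(C)(C)OC
Why: Acid-catalysed transketalisation should close the five-membered isopropylidene ketal of the catechol, a group stable to base and to NBS that is later removed by aqueous acid with release of acetone only, and any aldehyde dimethyl acetal should revert on work-up.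

Step 4
Reactants: 4 6,7-dibromo-2,2-dimethyl-1,3-benzodioxole-5-carbaldehyde; 5 Meldrum's acid (2,2-dimethyl-1,3-dioxane-4,6-dione)
Product: 7 5-[(6,7-dibromo-2,2-dimethyl-1,3-benzodioxol-5-yl)methyl]-2,2-dimethyl-1,3-dioxane-4,6-dione, via arylidene Meldrum's acid 6 (not isolated)
Conditions: Hantzsch ester (diethyl 2,6-dimethyl-1,4-dihydropyridine-3,5-dicarboxylate, 1.1 equiv), L-proline (10 mol %), EtOH, rt
Reagents that add atoms: none
Why: Knoevenagel condensation followed by transfer hydrogenation of the highly electrophilic arylidene 6 by the Hantzsch ester (three-component reductive alkylation) should turn the aldehyde carbon into the future CH2 bridge without touching the aryl bromides, and no stereocentre is formed.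

Step 5
Reactants: 7 5-[(6,7-dibromo-2,2-dimethyl-1,3-benzodioxol-5-yl)methyl]-2,2-dimethyl-1,3-dioxane-4,6-dione
Product: 8 3-(6,7-dibromo-2,2-dimethyl-1,3-benzodioxol-5-yl)-2-(methoxycarbonyl)propanoic acid (racemic)
Conditions: MeOH, reflux
Reagents that add atoms: methanol CO
Why: Alcoholysis of a monosubstituted Meldrum's acid should open the ring to the malonic half-ester with loss of acetone, at a temperature well below that of decarboxylation, and the new stereocentre is left racemic because it is erased in step 7.

Step 6
Reactants: 8 3-(6,7-dibromo-2,2-dimethyl-1,3-benzodioxol-5-yl)-2-(methoxycarbonyl)propanoic acid; 9 1-methoxy-1,3-bis(trimethylsilyloxy)buta-1,3-diene (Chan's diene)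
Product: 11 dimethyl 2-[(6,7-dibromo-2,2-dimethyl-1,3-benzodioxol-5-yl)methyl]-3,5-dioxoheptanedioate (racemic; keto–enol mixture), via malonyl half-ester chloride 10 (not isolated)
Conditions: (COCl)2 (1.3 equiv), DMF (cat.), CH2Cl2, 0 °C to rt, evaporate; then 9 (1.5 equiv), CH2Cl2, −78 to 20 °C; aq. NH4Cl
Reagents that add atoms: none
Why: Acid chloride formation followed by Mukaiyama-type C-acylation of the 1,3-bis(silyl enol ether) at its terminal carbon should give the open-chain tetracarbonyl compound without any base, so that the acidic malonyl C–H of 10 is not deprotonated, and the silyl ketene acetal end is hydrolysed to the methyl ester on work-up.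

Step 7
Reactants: 11 dimethyl 2-[(6,7-dibromo-2,2-dimethyl-1,3-benzodioxol-5-yl)methyl]-3,5-dioxoheptanedioate
Product: 13 methyl 3-[(6,7-dibromo-2,2-dimethyl-1,3-benzodioxol-5-yl)methyl]-2,4,6-trihydroxybenzoate, via trioxocyclohexanecarboxylate 12 (not isolated)
Conditions: NaOMe (4 equiv), MeOH, 0 to 45 °C, Ar; then cold 1 M HCl
Reagents that add atoms: none
Why: Methoxide should convert 11 into its polyenolate, in which the carbanion of the doubly activated C6 methylene (between the C5 ketone and the C7 ester) adds to the C1 ester carbonyl and expels methoxide, an intramolecular Claisen (Dieckmann) condensation that forms the C1–C6 bond and gives trione 12, which enolises at once to the aromatic phenoxide of 13. The closest known reaction type is the biomimetic Claisen cyclisation of 3,5,7-triketo esters to acylphloroglucinols and of 3,5-dioxopimelates to 2,4,6-trihydroxybenzoates. Ring B is closed in the 6-exo-trig mode, all six ring carbons coming from the open chain (C1 to C3 from the malonate unit, C4 to C6 from the acetoacetate unit). No stereocentre is set, since the two sp3 ring carbons of 12 become aromatic. The step needs C-acylation by C6 rather than lactonisation to a 4-hydroxy-2-pyrone or closure of C2 onto C7, which would give a quaternary, non-aromatisable trione; both side paths are reversible in NaOMe/MeOH, no aldol mode can give a six-membered ring, and only the wanted closure is drawn out of the equilibria by aromatisation.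

Step 8
Reactants: 13 methyl 3-[(6,7-dibromo-2,2-dimethyl-1,3-benzodioxol-5-yl)methyl]-2,4,6-trihydroxybenzoate
Product: 14 methyl 3-bromo-5-[(6,7-dibromo-2,2-dimethyl-1,3-benzodioxol-5-yl)methyl]-2,4,6-trihydroxybenzoate
Conditions: NBS (1.0 equiv), THF, −78 to 0 °C, dark
Reagents that add atoms: N-bromosuccinimide O=C1CCC(=O)N1Br
Why: Electrophilic aromatic bromination should occur at C5 of the benzoate ring, the single unsubstituted carbon of ring B flanked by two hydroxyls, because the ester blocks the only other position and the dibrominated, ketal-protected ring A is far less nucleophilic.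

Step 9
Reactants: 14 methyl 3-bromo-5-[(6,7-dibromo-2,2-dimethyl-1,3-benzodioxol-5-yl)methyl]-2,4,6-trihydroxybenzoate
Product: 17 vidalol A (2-bromo-4-[(2,3-dibromo-4,5-dihydroxyphenyl)methyl]benzene-1,3,5-triol; achiral), via trihydroxybenzoic acid 15 (not isolated), via decarboxylated acetonide 16 (not isolated)
Conditions: NaOH (2 M aq., 6 equiv), MeOH, 60 °C, Ar; then 6 M HCl to ca. 3 M, THF, 55 °C, Ar
Reagents that add atoms: none
Why: Saponification of the salicylate-type ester, protodecarboxylation of the resulting 2,4,6-trihydroxybenzoic acid through its ipso-protonated β-keto acid tautomer, and hydrolysis of the isopropylidene ketal in the same acidic medium should unmask the target while setting free only methanol, CO2 and acetone, none of which can alkylate ring B.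

Compound list
1 | 5-bromovanillin (3-bromo-4-hydroxy-5-methoxybenzaldehyde) | COc1cc(C=O)cc(Br)c1O | starting material
2 | 5,6-dibromovanillin (2,3-dibromo-4-hydroxy-5-methoxybenzaldehyde) | COc1cc(C=O)c(Br)c(Br)c1O | intermediate
3 | 2,3-dibromo-4,5-dihydroxybenzaldehyde | O=Cc1cc(O)c(O)c(Br)c1Br | intermediate
4 | 6,7-dibromo-2,2-dimethyl-1,3-benzodioxole-5-carbaldehyde | CC1(C)Oc2cc(C=O)c(Br)c(Br)c2O1 | intermediate
5 | Meldrum's acid (2,2-dimethyl-1,3-dioxane-4,6-dione) | CC1(C)OC(=O)CC(=O)O1 | starting material
6 | 5-[(6,7-dibromo-2,2-dimethyl-1,3-benzodioxol-5-yl)methylidene]-2,2-dimethyl-1,3-dioxane-4,6-dione (arylidene Meldrum's acid; not isolated) | CC1(C)OC(=O)C(=Cc2cc3OC(C)(C)Oc3c(Br)c2Br)C(=O)O1 | intermediate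
7 | 5-[(6,7-dibromo-2,2-dimethyl-1,3-benzodioxol-5-yl)methyl]-2,2-dimethyl-1,3-dioxane-4,6-dione | CC1(C)OC(=O)C(Cc2cc3OC(C)(C)Oc3c(Br)c2Br)C(=O)O1 | intermediate
8 | 3-(6,7-dibromo-2,2-dimethyl-1,3-benzodioxol-5-yl)-2-(methoxycarbonyl)propanoic acid (racemic) | COC(=O)C(Cc1cc2OC(C)(C)Oc2c(Br)c1Br)C(=O)O | intermediate
9 | 1-methoxy-1,3-bis(trimethylsilyloxy)buta-1,3-diene (Chan's diene; geometry of the C1=C2 bond immaterial) | COC(O[Si](C)(C)C)=CC(=C)O[Si](C)(C)C | starting material
10 | methyl 2-(chlorocarbonyl)-3-(6,7-dibromo-2,2-dimethyl-1,3-benzodioxol-5-yl)propanoate (racemic; not isolated) | COC(=O)C(Cc1cc2OC(C)(C)Oc2c(Br)c1Br)C(Cl)=O | intermediate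
11 | dimethyl 2-[(6,7-dibromo-2,2-dimethyl-1,3-benzodioxol-5-yl)methyl]-3,5-dioxoheptanedioate (racemic; keto–enol mixture) | COC(=O)CC(=O)CC(=O)C(Cc1cc2OC(C)(C)Oc2c(Br)c1Br)C(=O)OC | intermediate
12 | methyl 3-[(6,7-dibromo-2,2-dimethyl-1,3-benzodioxol-5-yl)methyl]-2,4,6-trioxocyclohexane-1-carboxylate (keto tautomer of 13; mixture of stereoisomers; not isolated) | COC(=O)C1C(=O)CC(=O)C(Cc2cc3OC(C)(C)Oc3c(Br)c2Br)C1=O | intermediate
13 | methyl 3-[(6,7-dibromo-2,2-dimethyl-1,3-benzodioxol-5-yl)methyl]-2,4,6-trihydroxybenzoate | COC(=O)c1c(O)cc(O)c(Cc2cc3OC(C)(C)Oc3c(Br)c2Br)c1O | intermediate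
14 | methyl 3-bromo-5-[(6,7-dibromo-2,2-dimethyl-1,3-benzodioxol-5-yl)methyl]-2,4,6-trihydroxybenzoate | COC(=O)c1c(O)c(Br)c(O)c(Cc2cc3OC(C)(C)Oc3c(Br)c2Br)c1O | intermediate
15 | 3-bromo-5-[(6,7-dibromo-2,2-dimethyl-1,3-benzodioxol-5-yl)methyl]-2,4,6-trihydroxybenzoic acid (not isolated) | OC(=O)c1c(O)c(Br)c(O)c(Cc2cc3OC(C)(C)Oc3c(Br)c2Br)c1O | intermediate
16 | 2-bromo-4-[(6,7-dibromo-2,2-dimethyl-1,3-benzodioxol-5-yl)methyl]benzene-1,3,5-triol (not isolated) | Oc1cc(O)c(Br)c(O)c1Cc1cc2OC(C)(C)Oc2c(Br)c1Br | intermediate
17 | vidalol A (2-bromo-4-[(2,3-dibromo-4,5-dihydroxyphenyl)methyl]benzene-1,3,5-triol; no stereocentre) | Oc1cc(Cc2c(O)cc(O)c(Br)c2O)c(Br)c(Br)c1O | target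

Total steps: 9. Longest linear sequence: 9 steps (1 to 17).

Steps most likely to fail

Step 7: the ring closure may be diverted into lactonisation to a 4-hydroxy-2-pyrone or into retro-Claisen fragmentation of the β-dicarbonyl chain by methoxide before the C6 enolate reaches the C1 ester. The fallback would set out from aldehyde 4 and come back at 13 with ring B bought ready-made. Reduction of 4 with NaBH4 (MeOH, 0 °C) would give (6,7-dibromo-2,2-dimethyl-1,3-benzodioxol-5-yl)methanol F1. Acid-catalysed Friedel–Crafts benzylation (TsOH·H2O cat., HFIP, rt) of an excess of commercial methyl 2,4,6-trihydroxybenzoate F2, whose two free positions are equivalent, would then give 13.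

Step 6: the α-branched malonyl chloride may lose HCl to a ketene or be attacked through oxygen, and adventitious HCl may protodesilylate the diene, so that C-acylation at the diene terminus is outrun. The fallback would set out from 7 and come back at 13, moving the branch from the acid chloride to the silyl dienolate so that the unbranched acid chloride can be used.
- Hydrolytic decarboxylation of 7 (pyridine–water, reflux) would give 3-(6,7-dibromo-2,2-dimethyl-1,3-benzodioxol-5-yl)propanoic acid F3.
- Masamune–Brooks homologation (1,1'-carbonyldiimidazole, then Mg(O2CCH2CO2CH3)2, THF) would give methyl 5-(6,7-dibromo-2,2-dimethyl-1,3-benzodioxol-5-yl)-3-oxopentanoate F4.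
- Double silylation (Me3SiCl/Et3N, then LiN(iPr)2/Me3SiCl, −78 °C) would give the 1,3-bis(silyl enol ether) 6,7-dibromo-5-[5-methoxy-3,5-bis(trimethylsilyloxy)penta-2,4-dien-1-yl]-2,2-dimethyl-1,3-benzodioxole F5.
- Acylation of F5 at its terminal carbon with commercial methyl 3-chloro-3-oxopropanoate would give dimethyl 4-[(6,7-dibromo-2,2-dimethyl-1,3-benzodioxol-5-yl)methyl]-3,5-dioxoheptanedioate F6, the symmetrical isomer of 11, in which either Claisen closure under the conditions of step 7 should lead to 13.

Step 9: saponification of the fully substituted, doubly ortho-hydroxylated benzoate may be slow, and long exposure of the bromophloroglucinol to hot alkali and then acid may cause loss or transfer of the ring B bromine. The fallback would set out from 13 and come back at 16, removing the ester before any bromine sits on ring B. Saponification and decarboxylation of 13 (NaOH, MeOH–H2O, 60 °C; then pH 3, 40 °C) would give 2-[(6,7-dibromo-2,2-dimethyl-1,3-benzodioxol-5-yl)methyl]benzene-1,3,5-triol F7, whose two free ring B positions are equivalent. One equivalent of NBS at −78 °C would then give 16, from which brief treatment with aqueous HCl in THF would release 17.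

Further compounds
F1 | step 7 | (6,7-dibromo-2,2-dimethyl-1,3-benzodioxol-5-yl)methanol | CC1(C)Oc2cc(CO)c(Br)c(Br)c2O1
F2 | step 7 | methyl 2,4,6-trihydroxybenzoate | COC(=O)c1c(O)cc(O)cc1O
F3 | step 6 | 3-(6,7-dibromo-2,2-dimethyl-1,3-benzodioxol-5-yl)propanoic acid | OC(=O)CCc1cc2OC(C)(C)Oc2c(Br)c1Br
F4 | step 6 | methyl 5-(6,7-dibromo-2,2-dimethyl-1,3-benzodioxol-5-yl)-3-oxopentanoate | COC(=O)CC(=O)CCc1cc2OC(C)(C)Oc2c(Br)c1Br
F5 | step 6 | 6,7-dibromo-5-[5-methoxy-3,5-bis(trimethylsilyloxy)penta-2,4-dien-1-yl]-2,2-dimethyl-1,3-benzodioxole (mixture of double-bond isomers) | COC(O[Si](C)(C)C)=CC(O[Si](C)(C)C)=CCc1cc2OC(C)(C)Oc2c(Br)c1Br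
F6 | step 6 | dimethyl 4-[(6,7-dibromo-2,2-dimethyl-1,3-benzodioxol-5-yl)methyl]-3,5-dioxoheptanedioate | COC(=O)CC(=O)C(Cc1cc2OC(C)(C)Oc2c(Br)c1Br)C(=O)CC(=O)OC
F7 | step 9 | 2-[(6,7-dibromo-2,2-dimethyl-1,3-benzodioxol-5-yl)methyl]benzene-1,3,5-triol | Oc1cc(O)c(Cc2cc3OC(C)(C)Oc3c(Br)c2Br)c(O)c1
A1 | direct plan | 2,3-dibromo-4-(hydroxymethyl)-6-methoxyphenol | COc1cc(CO)c(Br)c(Br)c1O
A2 | direct plan | 2-bromo-1,3,5-trimethoxybenzene | COc1cc(OC)c(Br)c(OC)c1
A3 | direct plan | 2,3-dibromo-4-[(3-bromo-2,4,6-trimethoxyphenyl)methyl]-6-methoxyphenol | COc1cc(Cc2c(OC)cc(OC)c(Br)c2OC)c(Br)c(Br)c1O
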